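**Strategy**

Everything rests on the biaryl bond between C5' of ring B of the (2S)-flavanone unit and C8 of ring A of the flavone unit. Both carbons lie ortho to oxygen: C8, flanked by O7 and O1, is the site where a per-benzylated luteolin is iodinated and then zincated, and C5', next to O4', carries a bromide. A Negishi coupling joins the two complete, protected flavonoid halves in one operation under non-basic conditions, so the base-labile C2 stereocentre, set earlier by rhodium-catalysed asymmetric conjugate addition of the ring-B boronic acid to a chromone, survives. The precursor pair is an arylzinc iodide of tetra-O-benzylluteolin and a 5'-bromoflavanone.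

Key step: step 7

Remark: the new biaryl axis carries three ortho substituents (O4', O7, O1) and is taken as freely rotating at room temperature, so C2 of the flavanone is the only stereo-element to control.

**Route**

Step 1
Reactants: 1 luteolin
Product: 2 5,7-bis(benzyloxy)-2-[3,4-bis(benzyloxy)phenyl]-4H-chromen-4-one (tetra-O-benzylluteolin)
Conditions: BnBr (6 equiv), K2CO3, cat. n-Bu4NI, DMF, 80 °C
Reagents that add atoms: benzyl bromide, BrCc1ccccc1
Why: Fourfold Williamson ether synthesis; excess benzyl bromide in hot DMF should also alkylate the hydrogen-bonded 5-OH, which must be capped so that the later iodination is steered to C8 and not to C6.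

Step 2
Reactants: 2 tetra-O-benzylluteolin
Product: 3 5,7-bis(benzyloxy)-2-[3,4-bis(benzyloxy)phenyl]-8-iodo-4H-chromen-4-one
Conditions: NIS (1.1 equiv), CF3CO2H (0.3 equiv), CH2Cl2–MeCN, 0 °C to rt
Reagents that add atoms: N-iodosuccinimide, O=C1CCC(=O)N1I
Why: Electrophilic aromatic iodination should occur on ring A, the most electron-rich ring, at C8, which is activated by O7 (ortho), O1 (ortho) and O5 (para) and is less hindered than C6 between two benzyloxy groups, as is usual for 5,7-dialkoxyflavones.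

Step 3
Reactants: 4 3-bromobenzene-1,2-diol (3-bromocatechol)
Product: 5 1-bromo-2,3-bis(methoxymethoxy)benzene
Conditions: NaH (2.5 equiv), MOMCl (2.4 equiv), DMF, 0 °C to rt
Reagents that add atoms: chloromethyl methyl ether, COCCl
Why: Double O-alkylation of the catechol dianion (Williamson-type acetal formation) installs a protecting group without aromatic C–H bonds, which the next step requires.

Step 4
Reactants: 5 1-bromo-2,3-bis(methoxymethoxy)benzene
Product: 7 [3-bromo-4,5-bis(methoxymethoxy)phenyl]boronic acid, via pinacol boronate 6 (not isolated)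
Conditions: [Ir(OMe)(cod)]2 (1.5 mol%), 4,4'-di-tert-butyl-2,2'-bipyridine (3 mol%), B2pin2 (1.0 equiv), THF, 60 °C; then NaIO4, NH4OAc, acetone–H2O, rt
Reagents that add atoms: bis(pinacolato)diboron, CC1(C)OB(B2OC(C)(C)C(C)(C)O2)OC1(C)C; water, O
Why: Sterically controlled iridium-catalysed aromatic C–H borylation should touch only C5, the single ring C–H without an ortho substituent, and periodate cleavage of the liberated pinacol then frees the boronic acid under neutral conditions that spare the MOM ethers.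

Step 5
Reactants: 8 1-[2,4-bis(benzyloxy)-6-hydroxyphenyl]ethan-1-one
Product: 10 5,7-bis(benzyloxy)-4H-chromen-4-one, via enaminone 9 (not isolated)
Conditions: Me2NCH(OMe)2, toluene, 100 °C; then conc. HCl, CH2Cl2, 40 °C
Reagents that add atoms: N,N-dimethylformamide dimethyl acetal, COC(OC)N(C)C
Why: Condensation of the methyl ketone with the amide acetal gives the enaminone, and acid then triggers 6-endo-trig addition of the phenol followed by loss of dimethylamine (enaminone chromone synthesis).

Step 6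
Reactants: 10 5,7-bis(benzyloxy)-4H-chromen-4-one, 7 [3-bromo-4,5-bis(methoxymethoxy)phenyl]boronic acid
Product: 11 (2S)-5,7-bis(benzyloxy)-2-[3-bromo-4,5-bis(methoxymethoxy)phenyl]chroman-4-one
Conditions: [Rh(OH)((S)-MeO-F12-BIPHEP)]2 (3 mol% Rh), 7 (2.5 equiv), toluene–H2O (10:1), 30 °C
Reagents that add atoms: none
Why: Hayashi–Miyaura asymmetric 1,4-addition: the aryl-rhodium species carrying the C2-symmetric bisphosphine inserts the C2=C3 bond on one face, which sets C2 as (S) (the (S)-ligand is predicted by analogy with cyclic enones, its antipode being used should the sense prove opposite), and the electron-poor ligand gives a catalyst active enough for the 5-alkoxychromone at a temperature where the flavanone does not ring-open, while the C–Br bond is inert to monovalent rhodium.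

Step 7
Reactants: 3 5,7-bis(benzyloxy)-2-[3,4-bis(benzyloxy)phenyl]-8-iodo-4H-chromen-4-one, 11 (2S)-5,7-bis(benzyloxy)-2-[3-bromo-4,5-bis(methoxymethoxy)phenyl]chroman-4-one
Product: 13 (2S)-5,7-bis(benzyloxy)-2-[3-{5,7-bis(benzyloxy)-2-[3,4-bis(benzyloxy)phenyl]-4-oxo-4H-chromen-8-yl}-4,5-bis(methoxymethoxy)phenyl]chroman-4-one, via arylzinc iodide 12 (not isolated)
Conditions: 3 (1.4 equiv), Zn dust (BrCH2CH2Br/Me3SiCl-activated), LiCl, THF, 50 °C; filter; then 11, Pd2(dba)3 (2.5 mol%), RuPhos (10 mol%), THF–NMP, 65 °C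
Reagents that add atoms: none
Why: LiCl-assisted insertion of zinc into the C8–I bond of 3 gives arylzinc iodide 12, which transmetalates to the arylpalladium bromide formed by oxidative addition of zerovalent palladium/RuPhos into the C5'–Br bond of 11, and reductive elimination forms the C5'–C8 biaryl bond. The closest known reaction type is the Negishi coupling of 2,6-dialkoxyarylzinc halides with ortho-substituted aryl bromides to tri-ortho-substituted biaryls. No ring is closed and no stereocentre is created; the new axis is not expected to be configurationally stable. The step needs site selectivity, which the halogens placed through steps 2 and 3–4 secure (C8 not C6, C5' not C2' or C6'), and cross- over homo-coupling, which the fixed nucleophile and electrophile roles secure. It also needs retention of the (2S) centre, which should hold because the arylzinc is neither basic nor nucleophilic enough to enolise or attack the flavanone and flavone carbonyls, whereas the aqueous base of a Suzuki coupling could open ring C of the flavanone by retro-oxa-Michael reaction.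

Step 8
Reactants: 13 protected biflavonoid
Product: 14 (2S)-5,7-bis(benzyloxy)-2-[3-{5,7-bis(benzyloxy)-2-[3,4-bis(benzyloxy)phenyl]-4-oxo-4H-chromen-8-yl}-4,5-dihydroxyphenyl]chroman-4-one
Conditions: 3 M HCl (aq), MeOH–THF (1:1), 45 °C
Reagents that add atoms: none
Why: Acid-catalysed acetal methanolysis removes both MOM groups, while the benzyl ethers, the flavone and the flavanone (whose ring opening needs base) should be unaffected.

Step 9
Reactants: 14 hexa-O-benzyl catechol
Product: 15 (2S)-2-{3-[2-(3,4-dihydroxyphenyl)-5,7-dihydroxy-4-oxo-4H-chromen-8-yl]-4,5-dihydroxyphenyl}-5,7-dihydroxychroman-4-one (target)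
Conditions: H2 (1 atm), 10% Pd/C, THF–MeOH, rt
Reagents that add atoms: none
Why: Heterogeneous hydrogenolysis of the six benzyl ethers under neutral conditions should leave the flavone C2=C3 bond, both carbonyl groups and the C2 stereocentre untouched.

**Compound list**

1 | luteolin, 2-(3,4-dihydroxyphenyl)-5,7-dihydroxy-4H-chromen-4-one | O=c1cc(-c2ccc(O)c(O)c2)oc2cc(O)cc(O)c12 | starting material
2 | 5,7-bis(benzyloxy)-2-[3,4-bis(benzyloxy)phenyl]-4H-chromen-4-one | O=c1cc(-c2ccc(OCc3ccccc3)c(OCc3ccccc3)c2)oc2cc(OCc3ccccc3)cc(OCc3ccccc3)c12 | intermediate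
3 | 5,7-bis(benzyloxy)-2-[3,4-bis(benzyloxy)phenyl]-8-iodo-4H-chromen-4-one | O=c1cc(-c2ccc(OCc3ccccc3)c(OCc3ccccc3)c2)oc2c(I)c(OCc3ccccc3)cc(OCc3ccccc3)c12 | intermediate
4 | 3-bromobenzene-1,2-diol | Oc1cccc(Br)c1O | starting material
5 | 1-bromo-2,3-bis(methoxymethoxy)benzene | COCOc1cccc(Br)c1OCOC | intermediate
6 | 2-[3-bromo-4,5-bis(methoxymethoxy)phenyl]-4,4,5,5-tetramethyl-1,3,2-dioxaborolane | COCOc1cc(B2OC(C)(C)C(C)(C)O2)cc(Br)c1OCOC | intermediate
7 | [3-bromo-4,5-bis(methoxymethoxy)phenyl]boronic acid | COCOc1cc(B(O)O)cc(Br)c1OCOC | intermediate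
8 | 1-[2,4-bis(benzyloxy)-6-hydroxyphenyl]ethan-1-one | CC(=O)c1c(O)cc(OCc2ccccc2)cc1OCc1ccccc1 | starting material
9 | (E)-1-[2,4-bis(benzyloxy)-6-hydroxyphenyl]-3-(dimethylamino)prop-2-en-1-one | CN(C)/C=C/C(=O)c1c(O)cc(OCc2ccccc2)cc1OCc1ccccc1 | intermediate
10 | 5,7-bis(benzyloxy)-4H-chromen-4-one | O=c1ccoc2cc(OCc3ccccc3)cc(OCc3ccccc3)c12 | intermediate
11 | (2S)-5,7-bis(benzyloxy)-2-[3-bromo-4,5-bis(methoxymethoxy)phenyl]chroman-4-one | O=C1C[C@@H](c2cc(OCOC)c(OCOC)c(Br)c2)Oc2cc(OCc3ccccc3)cc(OCc3ccccc3)c21 | intermediate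
12 | {5,7-bis(benzyloxy)-2-[3,4-bis(benzyloxy)phenyl]-4-oxo-4H-chromen-8-yl}zinc iodide (LiCl complex) | O=c1cc(-c2ccc(OCc3ccccc3)c(OCc3ccccc3)c2)oc2c([Zn]I)c(OCc3ccccc3)cc(OCc3ccccc3)c12 | intermediate
13 | (2S)-5,7-bis(benzyloxy)-2-[3-{5,7-bis(benzyloxy)-2-[3,4-bis(benzyloxy)phenyl]-4-oxo-4H-chromen-8-yl}-4,5-bis(methoxymethoxy)phenyl]chroman-4-one | O=C1C[C@@H](c2cc(OCOC)c(OCOC)c(-c3c(OCc4ccccc4)cc(OCc4ccccc4)c4c(=O)cc(-c5ccc(OCc6ccccc6)c(OCc6ccccc6)c5)oc34)c2)Oc2cc(OCc3ccccc3)cc(OCc3ccccc3)c21 | intermediate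
14 | (2S)-5,7-bis(benzyloxy)-2-[3-{5,7-bis(benzyloxy)-2-[3,4-bis(benzyloxy)phenyl]-4-oxo-4H-chromen-8-yl}-4,5-dihydroxyphenyl]chroman-4-one | O=C1C[C@@H](c2cc(O)c(O)c(-c3c(OCc4ccccc4)cc(OCc4ccccc4)c4c(=O)cc(-c5ccc(OCc6ccccc6)c(OCc6ccccc6)c5)oc34)c2)Oc2cc(OCc3ccccc3)cc(OCc3ccccc3)c21 | intermediate
15 | (2S)-2-{3-[2-(3,4-dihydroxyphenyl)-5,7-dihydroxy-4-oxo-4H-chromen-8-yl]-4,5-dihydroxyphenyl}-5,7-dihydroxychroman-4-one | O=C1C[C@@H](c2cc(O)c(O)c(-c3c(O)cc(O)c4c(=O)cc(-c5ccc(O)c(O)c5)oc34)c2)Oc2cc(O)cc(O)c21 | target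

**Count**

Total steps: 9. Longest linear sequence: 6 steps (steps 3, 4, 6, 7, 8, 9, from 3-bromocatechol 4 to 15).

**Steps most likely to fail**

Step 7. Zinc insertion into the hindered, electron-rich C8–I bond may be sluggish, the arylzinc may be protonated before coupling, transmetalation at a carbon flanked by two oxygens may be slow, and zinc halide Lewis acidity could promote ring opening and loss of enantiopurity. The fallback is a Suzuki–Miyaura coupling run at the flavan-4-ol oxidation level, where C2 cannot epimerise through an enolate. It sets out from 11: NaBH4 in MeOH–THF at 0 °C should give the 2,4-cis alcohol (2S,4S)-5,7-bis(benzyloxy)-2-[3-bromo-4,5-bis(methoxymethoxy)phenyl]chroman-4-ol F1. Miyaura borylation (B2pin2, Pd(dppf)Cl2, KOAc, dioxane, 85 °C) should give the pinacol boronate of this flavan-4-ol F2. Coupling of F2 with iodide 3 (Pd(OAc)2, SPhos, K3PO4, toluene–H2O, 80 °C) should give the biaryl flavan-4-ol F3. Dess–Martin periodinane with NaHCO3 in CH2Cl2 then restores the ketone, and the route is rejoined at 13.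

Step 6. The 5-alkoxychromone may react slowly, the boronic acid may protodeboronate, reversible ring opening of the rhodium enolate may erode the enantiomeric purity, or the sense of induction may be opposite to the prediction. The fallback replaces asymmetric catalysis by a racemic synthesis with kinetic resolution and sets out from 8. Purchased 3-bromo-4,5-dihydroxybenzaldehyde is protected (NaH, MOMCl, DMF) as 3-bromo-4,5-bis(methoxymethoxy)benzaldehyde F4. Claisen–Schmidt condensation of F4 with 8 (KOH, EtOH, rt) should give the 2'-hydroxychalcone F5. NaOAc in refluxing EtOH should cyclise it to the racemic flavanone F6. Asymmetric transfer hydrogenation with RhCl[(R,R)-TsDPEN](C5Me5) (or its antipode, chosen on a model so that the (2R)-ketone reacts fast) and HCO2H/Et3N should reduce the (2R)-enantiomer to the (2R,4R)-flavan-4-ol F7. The unreacted (2S)-ketone is separated by chromatography and rejoins the route at 11.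

Step 2. Iodination may be poorly regioselective (attack at C6 or on ring B, or double iodination). The fallback fixes the iodine position before the pyranone ring is built and sets out from 8. Iodination ortho to the free hydroxyl (I2, HIO3, EtOH–H2O, 40 °C) should give 1-[4,6-bis(benzyloxy)-2-hydroxy-3-iodophenyl]ethan-1-one F8, whose substitution pattern can be proven on the small molecule. Claisen–Schmidt condensation with purchased 3,4-bis(benzyloxy)benzaldehyde (KOH, EtOH) should give the iodochalcone F9. Oxidative cyclisation (cat. I2, DMSO, 120 °C) closes the flavone through the hydroxyl next to the iodine and rejoins the route at 3.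

**Further compounds**

F1 | step 7 | (2S,4S)-5,7-bis(benzyloxy)-2-[3-bromo-4,5-bis(methoxymethoxy)phenyl]chroman-4-ol | O[C@H]1C[C@@H](c2cc(OCOC)c(OCOC)c(Br)c2)Oc2cc(OCc3ccccc3)cc(OCc3ccccc3)c12
F2 | step 7 | (2S,4S)-5,7-bis(benzyloxy)-2-[3,4-bis(methoxymethoxy)-5-(4,4,5,5-tetramethyl-1,3,2-dioxaborolan-2-yl)phenyl]chroman-4-ol | O[C@H]1C[C@@H](c2cc(OCOC)c(OCOC)c(B3OC(C)(C)C(C)(C)O3)c2)Oc2cc(OCc3ccccc3)cc(OCc3ccccc3)c12
F3 | step 7 | 5,7-bis(benzyloxy)-2-[3,4-bis(benzyloxy)phenyl]-8-{5-[(2S,4S)-5,7-bis(benzyloxy)-4-hydroxychroman-2-yl]-2,3-bis(methoxymethoxy)phenyl}-4H-chromen-4-one | O[C@H]1C[C@@H](c2cc(OCOC)c(OCOC)c(-c3c(OCc4ccccc4)cc(OCc4ccccc4)c4c(=O)cc(-c5ccc(OCc6ccccc6)c(OCc6ccccc6)c5)oc34)c2)Oc2cc(OCc3ccccc3)cc(OCc3ccccc3)c12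
F4 | step 6 | 3-bromo-4,5-bis(methoxymethoxy)benzaldehyde | COCOc1cc(C=O)cc(Br)c1OCOC
F5 | step 6 | (E)-1-[2,4-bis(benzyloxy)-6-hydroxyphenyl]-3-[3-bromo-4,5-bis(methoxymethoxy)phenyl]prop-2-en-1-one | O=C(/C=C/c1cc(OCOC)c(OCOC)c(Br)c1)c1c(O)cc(OCc2ccccc2)cc1OCc1ccccc1
F6 | step 6 | racemic 5,7-bis(benzyloxy)-2-[3-bromo-4,5-bis(methoxymethoxy)phenyl]chroman-4-one | O=C1CC(c2cc(OCOC)c(OCOC)c(Br)c2)Oc2cc(OCc3ccccc3)cc(OCc3ccccc3)c21
F7 | step 6 | (2R,4R)-5,7-bis(benzyloxy)-2-[3-bromo-4,5-bis(methoxymethoxy)phenyl]chroman-4-ol | O[C@@H]1C[C@H](c2cc(OCOC)c(OCOC)c(Br)c2)Oc2cc(OCc3ccccc3)cc(OCc3ccccc3)c12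
F8 | step 2 | 1-[4,6-bis(benzyloxy)-2-hydroxy-3-iodophenyl]ethan-1-one | CC(=O)c1c(O)c(I)c(OCc2ccccc2)cc1OCc1ccccc1
F9 | step 2 | (E)-1-[4,6-bis(benzyloxy)-2-hydroxy-3-iodophenyl]-3-[3,4-bis(benzyloxy)phenyl]prop-2-en-1-one | O=C(/C=C/c1ccc(OCc2ccccc2)c(OCc2ccccc2)c1)c1c(O)c(I)c(OCc2ccccc2)cc1OCc1ccccc1
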